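Readings and results are simulated on assumed constants; noise was put on by code.

I decide to reckon these flasks from one ratio read off the runs, not from fitted rate constants.

all flasks: free monomer 0.10 M (fed, over 50 min)
- delta: transfer agent 0.010 M; initiator 2.5 mol%; temperature −25 °C; run made earlier; the fed solution adds 0.20 times the starting volume
- eta: transfer agent 0.010 M; initiator 10 mol%; temperature −10 °C; run made earlier; the fed solution adds 0.20 times the starting volume
- Thursday's: transfer agent 0.0100 M; initiator 5 mol%; temperature −20 °C; the fed solution adds 0.20 times the starting volume; time 1.5 h
- Friday's: transfer agent 0.0100 M; initiator 5 mol%; temperature 0 °C; the fed solution adds 0.20 times the starting volume; time 1.5 h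

| run | time / min | monomer in chains / % | free monomer / % |
|---|---|---|---|
| delta | 12.0 | 3.0 | 21.4 |
| delta | 25.0 | 7.2 | 44.4 |
| delta | 40.0 | 9.7 | 69.9 |
| delta | 50.0 | 13.0 | 88.1 |
| delta | 60.0 | 14.4 | 85.4 |
| delta | 80.0 | 16.1 | 84.6 |
| eta | 4.00 | 3.9 | 4.1 |
| eta | 6.00 | 6.3 | 5.1 |
| eta | 10.0 | 11.0 | 8.2 |
| eta | 15.0 | 14.5 | 15.4 |
| eta | 25.0 | 18.6 | 31.9 |
| eta | 50.0 | 19.7 | 79.8 |

(standard deviation of a reading: 0.5 percentage points)

- what is said of monomer in chains includes crystals
- amounts are per litre of the starting volume; all of the dose is in the solution fed
- crystals is a solid; its amount is given per volume of the solution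
- what was read earlier has a scatter of 0.5 percentage points, one standard deviation
- what may be going on: free monomer + initiator -> living end + monomer in chains; free monomer + living end -> monomer in chains + living end; living end + transfer agent -> dead chain; crystals <-> monomer in chains; living end -> dead end
- percentages count the whole charge, also what has not yet gone in

* which of these there is most of at the end, counted by the free monomer in it, Thursday's (monomer in chains / free monomer)
* which of these there is most of at the end, counted by the free monomer in it, Friday's (monomer in chains / free monomer)
* amount of the one of these that there is most of at the end, in percent of the free monomer charged, Thursday's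
* amount of the one of these that there is most of at the end, in percent of the free monomer charged, Friday's

The ratio is monomer in chains at the last reading divided by the initiator loading. Eta gives 1.97 at −10 °C and delta gives 6.44 at −25 °C. I call this the chain multiple, and delta's is larger than eta's, though the two runs differ in loading as well as in temperature. Its floor is one: each initiator that reacts puts one monomer in chains, provided the initiator is used up.

I freeze the multiple against loading, so free monomer at the end is the whole charge minus multiple times loading. I place Thursday's, between the two temperatures, from 67.8 % to 90.1 %. Delta was still climbing at its last reading, so that lower limit may sit too high. I place Friday's, warmer than eta, from 90.1 % to 95.0 %.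

To tighten this, I take the multiple's excess over one as falling by a constant ratio per degree. That gives a multiple of 4.06 on Thursday's and 1.31 on Friday's. My free monomer is therefore 79.7 % on Thursday's and 93.5 % on Friday's, in each more than my monomer in chains.

The forecast gives free monomer at 78 % on Thursday's and free monomer at 87 % on Friday's, saying for Friday's that “the activity dies within minutes, before much monomer has been fed”. Its Friday's value stands below my bracket.

Thursday's gives free monomer at 76.4 %. Friday's gives free monomer at 93.6 %, inside my bracket.

    free monomer + initiator → living end + monomer in chains (k = 19.0 M⁻¹ min⁻¹, Ea = 52.0 kJ mol⁻¹)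
    free monomer + living end → monomer in chains + living end, rate k2*[living end]*[free monomer] (k = 8.10 M⁻¹ min⁻¹, Ea = 36.0 kJ mol⁻¹)
    living end + transfer agent → dead chain (kL = 5.70 M⁻¹ min⁻¹, Ea = 44.0 kJ mol⁻¹)
    crystals ⇌ monomer in chains, rate k4*(cs4 - [monomer in chains]) while solid is left; crystals form when [monomer in chains] > cs4 (solubility = 1.70 mM, k = 1.80 min⁻¹)
    living end → dead end (k = 0.0220 min⁻¹, Ea = 80.0 kJ mol⁻¹)
    (constants at −20 °C)

Friday's ends with 0 % of its initiator, and its multiple reads 1.29, between the floor and eta's 1.97. The neighbouring flask is Friday's with 1.2 mol% of initiator. At the same temperature I keep my multiple of 1.31, so free monomer should stand at 98.4 %, inside the bracket from 97.6 % to 98.8 %. That neighbour ends with 0 % of its initiator, monomer in chains at 1.63 % and free monomer at 98.4 %.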